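**Retrosynthetic overview**

- Aspidin is cut back by removing the two C-butyryl groups (ring B C5′ by Friedel–Crafts acylation, ring A C1 by DCC/DMAP C-acylation), with the ring B phenols masked as benzyl ethers and the ring A enols as ethyl enol ethers.
- The strategy rests on C5 of ring A: this quaternary CMe2 carbon lies between the C4 enol carbon and the C6 ketone and holds ring A (C1 carrying butyryl, C2 C–OH, C3 carrying the CH2 bridge) in a non-aromatic form. Ring A is therefore closed directly as a 6,6-dimethylcyclohexa-2,4-dienone by inserting ethoxyacetylene between C6 and C3 of a 2-(ring B-methyl)-3-ethoxy-4,4-dimethylcyclobutenone (new bonds C6–C1 and C2–C3, closure C5–C6).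
- The cyclobutenone is cut into dimethylketene and a ring B benzyl ynol ether, and that into lithium ethoxyacetylide and the ring B benzylic bromide.
- Ring B comes complete from 2,4,6-trihydroxytoluene (formylation, methylation para to CHO, benzylation, reduction). Ring order: ring B (bought), the four-membered ring (step 7), ring A (step 8).

Key step: step 8

Remark: aspidin has no stereocentre; ring A is drawn throughout in the enol tautomer of the target SMILES, and the labels C1 to C6 of ring A are those of the overview, not the locants of the systematic names.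

**Route**

Step 1
Reactants: 1 2,4,6-trihydroxytoluene
Product: 3 2,4,6-trihydroxy-3-methylbenzaldehyde, via iminium salt 2 (not isolated)
Conditions: POCl3, DMF, EtOAc, 0 °C to rt; then H2O, 60 °C
Reagents that add atoms: N,N-dimethylformamide CN(C)C=O; water O
Why: Vilsmeier–Haack formylation of a phloroglucinol; the two free ring carbons of 1 are equivalent and the iminium group of 2 deactivates the ring, so a single formyl group should enter.

Step 2
Reactants: 3 2,4,6-trihydroxy-3-methylbenzaldehyde
Product: 4 2,6-dihydroxy-4-methoxy-3-methylbenzaldehyde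
Conditions: MeI (1.05 equiv), Li2CO3 (1.1 equiv), DMF, 40 °C
Reagents that add atoms: iodomethane CI
Why: Williamson O-methylation with a weak base and one equivalent of MeI should take the most acidic hydroxyl, the one para to the formyl group and the only one that cannot hydrogen-bond to it, which fixes OMe para to the future bridge carbon (formylation before methylation is what makes this choice possible).

Step 3
Reactants: 4 2,6-dihydroxy-4-methoxy-3-methylbenzaldehyde; 5 benzyl bromide
Product: 6 2,6-bis(benzyloxy)-4-methoxy-3-methylbenzaldehyde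
Conditions: 5 (2.4 equiv), K2CO3 (3 equiv), Bu4NI (cat.), DMF, 60 °C
Reagents that add atoms: benzyl bromide BrCc1ccccc1
Why: Double Williamson benzylation of the two remaining, chelated ortho phenols under more forcing conditions, each phenol taking one benzyl group so that two equivalents of 5 are consumed; the benzyl ethers survive acetylide, ketene and heat and are removed late by hydrogenolysis.

Step 4
Reactants: 6 2,6-bis(benzyloxy)-4-methoxy-3-methylbenzaldehyde
Product: 7 [2,6-bis(benzyloxy)-4-methoxy-3-methylphenyl]methanol
Conditions: NaBH4, THF/MeOH, 0 °C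
Reagents that add atoms: none
Why: Hydride reduction of an aryl aldehyde to the benzylic alcohol; the ethers are inert.

Step 5
Reactants: 7 [2,6-bis(benzyloxy)-4-methoxy-3-methylphenyl]methanol
Product: 8 1,3-bis(benzyloxy)-2-(bromomethyl)-5-methoxy-4-methylbenzene
Conditions: CBr4, PPh3, CH2Cl2, −20 to 0 °C; short basic-alumina plug, used at once
Reagents that add atoms: carbon tetrabromide BrC(Br)(Br)Br
Why: Appel bromination converts the readily ionised benzylic alcohol under neutral conditions, avoiding the acid that would set off self-condensation of this electron-rich bromide.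

Step 6
Reactants: 8 1,3-bis(benzyloxy)-2-(bromomethyl)-5-methoxy-4-methylbenzene; 9 ethoxyacetylene
Product: 11 1,3-bis(benzyloxy)-2-(3-ethoxyprop-2-yn-1-yl)-5-methoxy-4-methylbenzene, via lithium ethoxyacetylide 10 (not isolated)
Conditions: 9 (1.4 equiv, hexane solution), n-BuLi (1.3 equiv), THF, −78 °C; then DMPU, 8, −78 to 0 °C
Reagents that add atoms: none
Why: SN2 alkylation of a lithium alkoxyacetylide by a reactive benzylic bromide in a dipolar medium, the standard route to 1-ethoxy-1-alkynes; low temperature and no excess base should suppress propargyl-to-allenyl isomerisation.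

Step 7
Reactants: 11 1,3-bis(benzyloxy)-2-(3-ethoxyprop-2-yn-1-yl)-5-methoxy-4-methylbenzene; 12 isobutyryl chloride
Product: 14 2-[2,6-bis(benzyloxy)-4-methoxy-3-methylbenzyl]-3-ethoxy-4,4-dimethylcyclobut-2-en-1-one, via dimethylketene 13 (not isolated)
Conditions: 12 (2.5 equiv, slow addition), Et3N (3 equiv), toluene, 50 °C
Reagents that add atoms: none
Why: Ketene–ynol ether (2+2) cycloaddition with the ketene made by dehydrochlorination in the flask; the benzyl-bearing, nucleophilic alkyne carbon attacks the ketene carbonyl carbon, so CMe2 closes onto the ethoxy-bearing carbon and the 3-ethoxycyclobutenone results.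

Step 8
Reactants: 14 2-[2,6-bis(benzyloxy)-4-methoxy-3-methylbenzyl]-3-ethoxy-4,4-dimethylcyclobut-2-en-1-one; 9 ethoxyacetylene
Product: 18 4-[2,6-bis(benzyloxy)-4-methoxy-3-methylbenzyl]-3,5-diethoxy-6,6-dimethylcyclohexa-2,4-dien-1-one, via vinylketene 15 (not isolated), via 4-vinylcyclobutenone 16 (not isolated), via dienylketene 17 (not isolated)
Conditions: 9 (5 equiv), toluene, 90 °C, sealed tube, dark
Reagents that add atoms: none
Why: Proposed new method: heating should open 14 by four-electron electrocyclic ring opening to vinylketene 15, whose ketene C=C takes up ethoxyacetylene in a (2+2) cycloaddition to give 4-vinylcyclobutenone 16; 16 opens again to dienylketene 17, and ring A closes by a thermal disrotatory six-electron electrocyclisation of the ketene carbon (C6) onto the CMe2 terminus (C5), leaving the two alkyne carbons as C1 and C2 between C6 and C3. The closest known reactions are the Danheiser benzannulation of cyclobutenones with alkoxyalkynes, which runs through the same cascade but ends in a phenol, and the thermal reclosure of dienylketenes to 6,6-disubstituted cyclohexa-2,4-dienones; new is the fully substituted terminus, which leaves no hydrogen for tautomerisation and halts the cascade at the blocked dienone. Compound 18 has no stereocentre, and the quaternary centre of 16 is formed racemic and lost on ring opening. The selectivity needed is the regiochemistry of the ketene–ynol ether cycloaddition, which polarity secures: the terminal CH of the ynol ether, its nucleophilic end, attacks the electrophilic central carbon of the ketene, which places the ethoxy group on C2 beside the bridge-bearing C3. The 1,5-hydrogen shift from the inward methyl group of 15 and the fragmentation of ethoxyacetylene above about 100 °C are countered by a large excess of alkyne and a 90 °C bath, and a dienylketene of the wrong geometry can revert through 16.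

Step 9
Reactants: 18 4-[2,6-bis(benzyloxy)-4-methoxy-3-methylbenzyl]-3,5-diethoxy-6,6-dimethylcyclohexa-2,4-dien-1-one
Product: 19 4-[2,6-bis(benzyloxy)-4-methoxy-3-methylbenzyl]-3,5-dihydroxy-6,6-dimethylcyclohexa-2,4-dien-1-one
Conditions: 2 M aq. HCl, THF, 40 °C
Reagents that add atoms: water O
Why: Acid hydrolysis of vinylogous esters: the C2 ethoxy group is a β-alkoxy enone and the C4 ethoxy group becomes one once the first is cleaved, while benzyl ethers, the aryl methyl ether and the base-sensitive 2,2-dimethyl-1,3-dione unit tolerate dilute aqueous acid.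

Step 10
Reactants: 19 4-[2,6-bis(benzyloxy)-4-methoxy-3-methylbenzyl]-3,5-dihydroxy-6,6-dimethylcyclohexa-2,4-dien-1-one; 20 butyric acid
Product: 22 4-[2,6-bis(benzyloxy)-4-methoxy-3-methylbenzyl]-2-butanoyl-3,5-dihydroxy-6,6-dimethylcyclohexa-2,4-dien-1-one, via enol butyrate 21 (not isolated)
Conditions: DCC (1.2 equiv), DMAP (1.0 equiv), CH2Cl2, rt
Reagents that add atoms: none
Why: Steglich O-acylation followed by DMAP-mediated O-to-C acyl migration, the DCC/DMAP C-acylation of cyclic 1,3-diones, should place the butyryl group on C1, the only hydrogen-bearing carbon between two carbonyl carbons, giving the hydrogen-bonded triketone as the thermodynamic product while the benzyl-protected ring B cannot be esterified.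

Step 11
Reactants: 22 4-[2,6-bis(benzyloxy)-4-methoxy-3-methylbenzyl]-2-butanoyl-3,5-dihydroxy-6,6-dimethylcyclohexa-2,4-dien-1-one
Product: 23 2-butanoyl-4-(2,6-dihydroxy-4-methoxy-3-methylbenzyl)-3,5-dihydroxy-6,6-dimethylcyclohexa-2,4-dien-1-one
Conditions: H2 (1 atm), 10% Pd/C, EtOAc, rt
Reagents that add atoms: none
Why: Catalytic hydrogenolysis of aryl benzyl ethers; the push–pull enol double bonds of ring A, the methyl ether and the methylene bridge should be inert at ambient pressure and temperature.

Step 12
Reactants: 23 2-butanoyl-4-(2,6-dihydroxy-4-methoxy-3-methylbenzyl)-3,5-dihydroxy-6,6-dimethylcyclohexa-2,4-dien-1-one; 24 butyryl chloride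
Product: 25 aspidin
Conditions: 24 (1.5 equiv), TiCl4 (4 equiv), CH2Cl2, 0 °C to rt; then 1 M aq. HCl
Reagents that add atoms: none
Why: Friedel–Crafts acylation of a phloroglucinol-type ring, directed by the titanium phenoxide to the only free aromatic carbon (C5′, ortho to OH and OMe), while ring A is fully substituted and deactivated by its own acyl group.

**Compound list**

1 | 2,4,6-trihydroxytoluene | Cc1c(O)cc(O)cc1O | starting material
2 | N,N-dimethyl-1-(2,4,6-trihydroxy-3-methylphenyl)methaniminium chloride (not isolated) | C[N+](C)=Cc1c(O)cc(O)c(C)c1O.[Cl-] | intermediate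
3 | 2,4,6-trihydroxy-3-methylbenzaldehyde | Cc1c(O)cc(O)c(C=O)c1O | intermediate
4 | 2,6-dihydroxy-4-methoxy-3-methylbenzaldehyde | COc1cc(O)c(C=O)c(O)c1C | intermediate
5 | benzyl bromide | BrCc1ccccc1 | starting material
6 | 2,6-bis(benzyloxy)-4-methoxy-3-methylbenzaldehyde | COc1cc(OCc2ccccc2)c(C=O)c(OCc2ccccc2)c1C | intermediate
7 | [2,6-bis(benzyloxy)-4-methoxy-3-methylphenyl]methanol | COc1cc(OCc2ccccc2)c(CO)c(OCc2ccccc2)c1C | intermediate
8 | 1,3-bis(benzyloxy)-2-(bromomethyl)-5-methoxy-4-methylbenzene | COc1cc(OCc2ccccc2)c(CBr)c(OCc2ccccc2)c1C | intermediate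
9 | ethoxyacetylene | CCOC#C | starting material
10 | lithium ethoxyacetylide (not isolated) | CCOC#C[Li] | intermediate
11 | 1,3-bis(benzyloxy)-2-(3-ethoxyprop-2-yn-1-yl)-5-methoxy-4-methylbenzene | CCOC#CCc1c(OCc2ccccc2)cc(OC)c(C)c1OCc1ccccc1 | intermediate
12 | isobutyryl chloride | CC(C)C(=O)Cl | starting material
13 | dimethylketene (not isolated) | CC(C)=C=O | intermediate
14 | 2-[2,6-bis(benzyloxy)-4-methoxy-3-methylbenzyl]-3-ethoxy-4,4-dimethylcyclobut-2-en-1-one | CCOC1=C(Cc2c(OCc3ccccc3)c(C)c(OC)cc2OCc2ccccc2)C(=O)C1(C)C | intermediate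
15 | 2-[2,6-bis(benzyloxy)-4-methoxy-3-methylbenzyl]-3-ethoxy-4-methylpenta-1,3-dien-1-one (vinylketene, not isolated) | CCOC(=C(C)C)C(Cc1c(OCc2ccccc2)c(C)c(OC)cc1OCc1ccccc1)=C=O | intermediate
16 | 4-[2,6-bis(benzyloxy)-4-methoxy-3-methylbenzyl]-3-ethoxy-4-(1-ethoxy-2-methylprop-1-en-1-yl)cyclobut-2-en-1-one (racemic, not isolated) | CCOC1=CC(=O)C1(Cc1c(OCc2ccccc2)c(C)c(OC)cc1OCc1ccccc1)C(OCC)=C(C)C | intermediate
17 | (3E)-4-[2,6-bis(benzyloxy)-4-methoxy-3-methylbenzyl]-3,5-diethoxy-6-methylhepta-1,3,5-trien-1-one (dienylketene, ketenyl and alkenyl groups cis, not isolated) | CCO/C(C=C=O)=C(\Cc1c(OCc2ccccc2)c(C)c(OC)cc1OCc1ccccc1)C(OCC)=C(C)C | intermediate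
18 | 4-[2,6-bis(benzyloxy)-4-methoxy-3-methylbenzyl]-3,5-diethoxy-6,6-dimethylcyclohexa-2,4-dien-1-one | CCOC1=CC(=O)C(C)(C)C(OCC)=C1Cc1c(OCc2ccccc2)c(C)c(OC)cc1OCc1ccccc1 | intermediate
19 | 4-[2,6-bis(benzyloxy)-4-methoxy-3-methylbenzyl]-3,5-dihydroxy-6,6-dimethylcyclohexa-2,4-dien-1-one | O=C1C=C(O)C(Cc2c(OCc3ccccc3)c(C)c(OC)cc2OCc2ccccc2)=C(O)C1(C)C | intermediate
20 | butyric acid | CCCC(=O)O | starting material
21 | 6-[2,6-bis(benzyloxy)-4-methoxy-3-methylbenzyl]-5-hydroxy-4,4-dimethyl-3-oxocyclohexa-1,5-dien-1-yl butanoate (enol butyrate, not isolated) | CCCC(=O)OC1=CC(=O)C(C)(C)C(O)=C1Cc1c(OCc2ccccc2)c(C)c(OC)cc1OCc1ccccc1 | intermediate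
22 | 4-[2,6-bis(benzyloxy)-4-methoxy-3-methylbenzyl]-2-butanoyl-3,5-dihydroxy-6,6-dimethylcyclohexa-2,4-dien-1-one | CCCC(=O)C1=C(O)C(Cc2c(OCc3ccccc3)c(C)c(OC)cc2OCc2ccccc2)=C(O)C(C)(C)C1=O | intermediate
23 | 2-butanoyl-4-(2,6-dihydroxy-4-methoxy-3-methylbenzyl)-3,5-dihydroxy-6,6-dimethylcyclohexa-2,4-dien-1-one | CCCC(=O)C1=C(O)C(Cc2c(O)c(C)c(OC)cc2O)=C(O)C(C)(C)C1=O | intermediate
24 | butyryl chloride | CCCC(=O)Cl | starting material
25 | aspidin | CCCC(=O)C1=C(O)C(Cc2c(O)c(C)c(OC)c(C(=O)CCC)c2O)=C(O)C(C)(C)C1=O | target

**Step count**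

Total steps: 12. Longest linear sequence: 12 steps (1 to 25).

**Steps most likely to fail**

1. Step 8 (key step). The electrocyclic opening of the 4,4-dimethylcyclobutenone may need a temperature at which ethoxyacetylene fragments. The vinylketene may also be lost to the 1,5-hydrogen shift from its inward methyl group or to oligomerisation before the alkyne adds. The fallback uses known chemistry and takes ring A ready-made from an acylphloroglucinol instead of building it; it sets out from benzylic alcohol 7 and comes back to the route at 22. Commercial 1-(2,4,6-trihydroxyphenyl)butan-1-one is C,C-dimethylated with MeI and NaOMe in MeOH, the classical gem-dimethylation of an acylphloroglucinol, to give butyrylfilicinic acid F1. F1, used in excess, is then C-benzylated at its only free ring carbon by 7 under catalytic TsOH in CH2Cl2. This is a dehydrative Friedel–Crafts-type alkylation of an enolised 1,3-dicarbonyl by a stabilised benzylic cation and should give 22; steps 11 and 12 follow unchanged.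

2. Step 12. The Lewis acid may cause heterolysis and scrambling of the methylene bridge through ipso-protonation of the free phloroglucinol ring. It may also cause cyclodehydration of a bridge-flanking phenol onto a ring A carbonyl, or O-acylation that does not migrate to carbon. The fallback sets out from 22 and comes back at 25; it acylates ring B before the phenols are set free, so that no free ortho-phenol is present in the acid step. Compound 22 is treated with butyric acid 20, trifluoroacetic anhydride and catalytic H3PO4 in CH2Cl2 at rt, a Lewis-acid-free mixed-anhydride Friedel–Crafts acylation of a 1,3,5-trialkoxybenzene. Work-up with NaHCO3 in MeOH cleaves any ring A enol ester and should give 4-[2,6-bis(benzyloxy)-3-butanoyl-4-methoxy-5-methylbenzyl]-2-butanoyl-3,5-dihydroxy-6,6-dimethylcyclohexa-2,4-dien-1-one F2. Hydrogenolysis of F2 (H2, 10% Pd/C, EtOAc) then releases 25 as the last operation.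

3. Step 6. Bromide 8 may ionise and self-condense through the free ring B carbon before the acetylide captures it, and the propargylic ynol ether may isomerise to the allenyl ether under base. The fallback avoids both the benzylic halide and the acetylide alkylation; it sets out from alcohol 7 and comes back at cyclobutenone 14. Dimethylketene 13 (from 12 and Et3N) and ethoxyacetylene 9 give 3-ethoxy-4,4-dimethylcyclobut-2-en-1-one F3 by the known ketene–ynol ether cycloaddition. Cold dilute aqueous HCl hydrolyses F3 to 3-hydroxy-4,4-dimethylcyclobut-2-en-1-one F4, the enol of 2,2-dimethylcyclobutane-1,3-dione. F4, in excess, is C-benzylated by 7 under catalytic TsOH in CH2Cl2 to give 2-[2,6-bis(benzyloxy)-4-methoxy-3-methylbenzyl]-3-hydroxy-4,4-dimethylcyclobut-2-en-1-one F5. O-Ethylation of F5 with Et3OBF4 and iPr2NEt in CH2Cl2 gives 14 as a single enol ether, because the two carbonyl carbons of the dione are equivalent.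

**Further compounds**

F1 | step 8 | butyrylfilicinic acid (2-butanoyl-3,5-dihydroxy-6,6-dimethylcyclohexa-2,4-dien-1-one) | CCCC(=O)C1=C(O)C=C(O)C(C)(C)C1=O
F2 | step 12 | 4-[2,6-bis(benzyloxy)-3-butanoyl-4-methoxy-5-methylbenzyl]-2-butanoyl-3,5-dihydroxy-6,6-dimethylcyclohexa-2,4-dien-1-one | CCCC(=O)C1=C(O)C(Cc2c(OCc3ccccc3)c(C)c(OC)c(C(=O)CCC)c2OCc2ccccc2)=C(O)C(C)(C)C1=O
F3 | step 6 | 3-ethoxy-4,4-dimethylcyclobut-2-en-1-one | CCOC1=CC(=O)C1(C)C
F4 | step 6 | 3-hydroxy-4,4-dimethylcyclobut-2-en-1-one | OC1=CC(=O)C1(C)C
F5 | step 6 | 2-[2,6-bis(benzyloxy)-4-methoxy-3-methylbenzyl]-3-hydroxy-4,4-dimethylcyclobut-2-en-1-one | OC1=C(Cc2c(OCc3ccccc3)c(C)c(OC)cc2OCc2ccccc2)C(=O)C1(C)C
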